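## The problem

Angustone B is an achiral isoflavone built from four rings: the chromone (rings A and C), the aryl ring B on C3, and a 2,2-dimethyl-2H-pyran (ring D) fused angularly to ring B across C3'–C4' with its oxygen on C4'. The target has no stereocentre, so every selectivity question is one of regiochemistry:

- the prenyl group must sit on C6, between the 5- and 7-oxygens, and not on C8;
- the pyran must close onto the 4'-oxygen so that the 2'-hydroxyl stays free;
- of the three phloroglucinol oxygens of ring A, the one para to the prenyl group must become O1.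

The sensitive parts are the prenyl group flanked by two phenols (acid closes it to a chroman), the electron-rich chromene double bond (attacked by acids and electrophilic halogen, lost on hydrogenation) and the free polyphenol. This excludes methyl and benzyl ethers, strong Lewis acids and hydrogenolysis, and leaves acetal protection with a mild final unmasking.

The feature that opens the key step is the C3–C4 bond. C4 is an aryl carbonyl carbon on ring A. If the C2=C3 double bond is read as a dehydrated tertiary alcohol, C3 is also a carbonyl carbon, namely that of an aryl ketone on ring B. The two carbons are tethered through O1–C2, so joining them needs a polarity reversal at one carbonyl, within a six-membered ring closure.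

## Retrosynthesis

**Unmasking (18 from 17).** The last cut removes only the three methoxymethyl groups from the 5-, 7- and 2'-oxygens, leading from angustone B 18 to the tris-MOM isoflavone 17. Methyl ethers would need boron tribromide and benzyl ethers hydrogenolysis, and neither spares the prenyl and chromene alkenes. MOM ethers survive base, heat and carbene catalysis and fall to dilute acid. The forward step must be short and mild enough that the C6 prenyl group does not cyclise onto a freed phenol.

**Dehydration (17 from 15).** The C2=C3 double bond of 17 is traced to the tertiary alcohol 15 by formal addition of water with the hydroxyl on C3. Placing the hydroxyl on C3, and not on C2, is what turns C3 into a former ketone carbon and exposes the next cut. The forward step must lose the C3 hydroxyl together with a C2 hydrogen that is not acidified by the carbonyl. Enolate chemistry cannot do this, so the hydroxyl has to be activated as a leaving group.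

**The key cut (15 from 14).** Cutting C3–C4 of the 3-hydroxychroman-4-one 15 gives the keto-aldehyde 14, with a formyl group on ring A and an aryl ketone on ring B linked through the O1–C2 ether. The neighbouring cuts compare as follows:

- A cut at C3–C1' (metal-catalysed aryl–vinyl coupling) needs a pre-formed halogenated chromone and a doubly ortho-substituted ring B metal partner.
- A one-carbon closure at C2 needs Friedel–Crafts acylation of a prenylated phloroglucinol under Lewis acid.
- An oxidative 1,2-aryl shift needs oxidants that attack both alkenes.

The C3–C4 cut ends both halves in ordinary carbonyl groups that come with commercial materials. The aldehyde is the only group able to become an acyl anion equivalent. The forward reaction must make it the donor and the ketone the acceptor, and close ring C.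

**The ether (14 from 6 and 13).** Cutting O1–C2 divides 14 into the salicylaldehyde 6 and the α-bromoketone 13, two fragments of nearly equal size. The forward reaction is a phenoxide alkylation that must stop at the ether and not go on to an aldol closure.

**Ring B fragment (13 from 7 and 8).** The C–Br bond of 13 goes back to the methyl ketone 11, and its MOM ether to the chelated phenol 10. Ring D of 10 is cut at C3'–C4'' and O–C2'' to give 2,4-dihydroxyacetophenone 7 and 3-methylbut-2-enal 8. The acetyl carbon of 7 already sits where C3 will be. The hydrogen bond from the 2-hydroxyl to the acetyl group steers pyran closure to the 4-oxygen, which is the angular pattern required.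

**Ring A fragment (6 from 1 and 3).** The C6–prenyl bond of 6 is cut by a retro para-Claisen–Cope sequence to the aryl prenyl ether 4. This comes from the mono-phenol 2 and 1-bromo-3-methylbut-2-ene 3, and 2 from 2,4,6-trihydroxybenzaldehyde 1. The formyl group of 1 differentiates the three oxygens: its hydrogen bond leaves exactly one hydroxyl free in 2. The sigmatropic relay then carries the prenyl group to the carbon para to that oxygen, between the two MOM ethers, and returns the free phenol that becomes O1.

## Roads not taken

**Alternative 1:** The cut runs through ring D: the aryl–O bond, the aryl–C4 bond and the O–C2 bond of the chromene.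

- *Forward key step.* Fluoride releases a 3-alkoxybenzyne from the silyl triflate A2. The aryne adds to the carbonyl group of enal 8 in a formal (2+2) manner, and the benzoxete opens and recloses by oxa-6π electrocyclisation to 5-(methoxymethoxy)-2,2-dimethyl-2H-chromene A1.
- *Merits.* Conditions are neutral, and the alkoxy group directs the carbonyl oxygen to the distal aryne carbon, which gives the right chromene regiochemistry.
- *Weak points.* A1 carries no carbon at C6, so a directed metalation next to the MOM ether and an acylation or borylation must follow. A2 itself needs several steps. The problem it solves is one that 7 and 8 solve in a single step with the acetyl group already in place (compound 10).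
- *Comparison.* A metalated A1 coupled at C3–C1' would be a more proven isoflavone assembly than carbene catalysis on a hindered aldehyde. The chosen plan sets against this a shorter sequence and the use of both carbonyl carbons as they are bought.

**Alternative 2:** Ring B is cut completely (four ring bonds).

- *Forward key step.* Irradiation of the chromonyl diazoketone A4 triggers a Wolff rearrangement to a vinylketene. This combines with the prenylated siloxyalkyne A5 by (2+2) addition, four-electron ring opening and six-electron closure to give the phenol A3.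
- *Merits.* The substitution pattern of ring B is fixed by the annulation, and the chromone is complete before ring B exists.
- *Weak points.* The route builds a benzene ring that 7 supplies ready-made. A4 and A5 each need a multistep synthesis. A photoactive chromone has to survive irradiation. In A3 the 2'-hydroxyl is free and the 4'-oxygen is silylated, the reverse of what an oxidative closure of the 3'-prenyl group onto the 4'-oxygen needs, so protecting-group exchange and an oxidant in the presence of the ring A prenyl group follow.
- *Comparison.* It avoids the dehydration step and the hindered aldehyde of the chosen plan, but at roughly twice the step count.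

**Alternative 3:** Ring A is cut at C6–C7 and C7–C8, with C7 as a one-carbon linchpin.

- *Forward key step.* The doubly deprotonated pyranone A7 is carboxylated by dimethyl carbonate and closes by Dieckmann condensation. Enolisation gives 5,7-dihydroxy-3-[5-(methoxymethoxy)-2,2-dimethyl-2H-chromen-6-yl]-6-(3-methylbut-2-en-1-yl)-4H-chromen-4-one A6.
- *Merits.* The prenyl group is placed by construction, so the C6 versus C8 question never arises. Ring A appears with free phenols and only one MOM group remains. In this respect it is better than the chosen plan, which relies on the course of a sigmatropic relay.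
- *Weak points.* A7 is a tetrasubstituted pyranone whose synthesis is longer than that of 6. The dianion has two nucleophilic carbons and oxygen sites that can each acylate. Alkoxide can open the pyranone ring.
- *Comparison.* The chosen plan offers a ring A fragment in three steps from 1 by a rearrangement of a well-known type, and an overall shorter route.

Key step: step 8

Remark: the target is achiral. The stereocentres that appear on the way (C5 of 5, C3 of 15 and 16) are formed as racemates and vanish in the same or the next step, so no configuration has to be controlled.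

## Route

Step 1
Reactants: 1 2,4,6-trihydroxybenzaldehyde
Product: 2 2-hydroxy-4,6-bis(methoxymethoxy)benzaldehyde
Conditions: MOMCl (2.1 equiv), iPr2NEt, CH2Cl2, 0 °C to rt
Reagents that add atoms: chloromethyl methyl ether, COCCl
Why: Acetal protection of phenols (O-alkylation); the para hydroxyl and one ortho hydroxyl react, while the last ortho hydroxyl is held in a hydrogen bond to the formyl group and is left free.

Step 2
Reactants: 2 2-hydroxy-4,6-bis(methoxymethoxy)benzaldehyde; 3 1-bromo-3-methylbut-2-ene
Product: 4 2,4-bis(methoxymethoxy)-6-[(3-methylbut-2-en-1-yl)oxy]benzaldehyde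
Conditions: K2CO3, DMF, rt
Reagents that add atoms: none
Why: Williamson ether synthesis; the chelated phenoxide in a polar aprotic solvent is alkylated on oxygen by the primary allylic bromide at its unhindered terminus.

Step 3
Reactants: 4 2,4-bis(methoxymethoxy)-6-[(3-methylbut-2-en-1-yl)oxy]benzaldehyde
Product: 6 6-hydroxy-2,4-bis(methoxymethoxy)-3-(3-methylbut-2-en-1-yl)benzaldehyde, via ortho-dienone 5 (not isolated)
Conditions: PhNEt2, 200 °C, argon, sealed tube
Reagents that add atoms: none
Why: Aromatic Claisen rearrangement to the only free ortho carbon gives dienone 5, whose crowded tertiary allyl group moves on by Cope rearrangement to the para carbon between the two MOM ethers. Enolisation then returns a phenol that is hydrogen-bonded to the formyl group, the same para-Claisen–Cope course that is known for the corresponding 2-acyl aryl prenyl ethers.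

Step 4
Reactants: 7 2,4-dihydroxyacetophenone; 8 3-methylbut-2-enal
Product: 10 1-(5-hydroxy-2,2-dimethyl-2H-chromen-6-yl)ethan-1-one, via oxatriene 9 (not isolated)
Conditions: pyridine, 140 °C, sealed tube
Reagents that add atoms: none
Why: Base-mediated condensation of the enal at C3 of the resorcinol gives the ortho-quinone methide 9, which closes by oxa-6π electrocyclisation. The 2-hydroxyl stays hydrogen-bonded to the acetyl group, so the 4-oxygen closes the ring and the angular chromene results.

Step 5
Reactants: 10 1-(5-hydroxy-2,2-dimethyl-2H-chromen-6-yl)ethan-1-one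
Product: 11 1-[5-(methoxymethoxy)-2,2-dimethyl-2H-chromen-6-yl]ethan-1-one
Conditions: NaH, MOMCl, DMF, 0 °C to rt
Reagents that add atoms: chloromethyl methyl ether, COCCl
Why: O-alkylation of a phenoxide; the chelated phenol is the most acidic site and is deprotonated irreversibly by the hydride before the methyl ketone, so the acetal forms on oxygen only.

Step 6
Reactants: 11 1-[5-(methoxymethoxy)-2,2-dimethyl-2H-chromen-6-yl]ethan-1-one
Product: 13 2-bromo-1-[5-(methoxymethoxy)-2,2-dimethyl-2H-chromen-6-yl]ethan-1-one, via silyl enol ether 12 (not isolated)
Conditions: LiN(SiMe3)2, Me3SiCl, THF, −78 °C; then NBS, NaHCO3, THF, −78 to 0 °C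
Reagents that add atoms: N-bromosuccinimide, O=C1CCC(=O)N1Br
Why: α-Bromination of a ketone through its silyl enol ether; the ketone has a single enolisable position, the enol ether is far more nucleophilic than the chromene alkene, and no hydrogen bromide is set free that could cleave the MOM ether.

Step 7
Reactants: 6 6-hydroxy-2,4-bis(methoxymethoxy)-3-(3-methylbut-2-en-1-yl)benzaldehyde; 13 2-bromo-1-[5-(methoxymethoxy)-2,2-dimethyl-2H-chromen-6-yl]ethan-1-one
Product: 14 6-{2-[5-(methoxymethoxy)-2,2-dimethyl-2H-chromen-6-yl]-2-oxoethoxy}-2,4-bis(methoxymethoxy)-3-(3-methylbut-2-en-1-yl)benzaldehyde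
Conditions: K2CO3, DMF, 0 °C to rt
Reagents that add atoms: none
Why: Williamson ether synthesis with a highly reactive α-bromoketone; a mild carbonate base at or below room temperature stops at the ether, because the follow-up aldol closure onto the doubly ortho-substituted aldehyde (Rap–Stoermer condensation) needs heat.

Step 8
Reactants: 14 6-{2-[5-(methoxymethoxy)-2,2-dimethyl-2H-chromen-6-yl]-2-oxoethoxy}-2,4-bis(methoxymethoxy)-3-(3-methylbut-2-en-1-yl)benzaldehyde
Product: 15 racemic 3-hydroxy-5,7-bis(methoxymethoxy)-3-[5-(methoxymethoxy)-2,2-dimethyl-2H-chromen-6-yl]-6-(3-methylbut-2-en-1-yl)chroman-4-one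
Conditions: 2-(pentafluorophenyl)-6,7-dihydro-5H-pyrrolo[2,1-c][1,2,4]triazol-2-ium tetrafluoroborate (20 mol %), Et3N (20 mol %), toluene, rt to 40 °C, argon
Reagents that add atoms: none
Why: The carbene formed from the triazolium salt and Et3N adds to the ring A aldehyde, and proton transfer gives the Breslow intermediate, an acyl anion equivalent at the future C4. This enaminol attacks the carbonyl carbon of the tethered aryl ketone (the future C3), and collapse of the adduct releases the carbene and the tertiary α-ketol 15. The closest known reaction type is the carbene-catalysed intramolecular crossed aldehyde–ketone benzoin reaction of 2-(2-oxoalkoxy)benzaldehydes to 3-hydroxychroman-4-ones, aryl ketones included. Ring C closes in the 6-exo-trig mode, with the ketone C=O outside the forming ring. The new stereocentre at C3 is not controlled, since the catalyst is achiral, and the racemate is carried on because step 9 removes the centre. The step needs chemoselectivity (aldehyde as donor, ketone as acceptor) and must outrun both homo-benzoin coupling and base-induced aldol closure of the ketone enolate onto the aldehyde. The ketone cannot form a Breslow intermediate and is activated by its α-aryloxy group; the two ortho oxygens of the aldehyde hinder intermolecular coupling while the six-membered transition state stays accessible; and the weak amine base in catalytic amount keeps enolate chemistry slow.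

Step 9
Reactants: 15 racemic 3-hydroxy-5,7-bis(methoxymethoxy)-3-[5-(methoxymethoxy)-2,2-dimethyl-2H-chromen-6-yl]-6-(3-methylbut-2-en-1-yl)chroman-4-one
Product: 17 5,7-bis(methoxymethoxy)-3-[5-(methoxymethoxy)-2,2-dimethyl-2H-chromen-6-yl]-6-(3-methylbut-2-en-1-yl)-4H-chromen-4-one, via chlorosulfite 16 (not isolated)
Conditions: SOCl2, pyridine, CH2Cl2, 0 °C to rt
Reagents that add atoms: none
Why: Dehydration of a tertiary alcohol through its chlorosulfite ester; pyridine removes a C2 hydrogen anti to the leaving group, and any ionisation at C3 is supported by the 2,4-dioxygenated ring B. The product is a vinylogous ester (the chromone), which drives the elimination, and the excess pyridine protects the MOM ethers from hydrogen chloride.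

Step 10
Reactants: 17 5,7-bis(methoxymethoxy)-3-[5-(methoxymethoxy)-2,2-dimethyl-2H-chromen-6-yl]-6-(3-methylbut-2-en-1-yl)-4H-chromen-4-one
Product: 18 angustone B, 5,7-dihydroxy-3-(5-hydroxy-2,2-dimethyl-2H-chromen-6-yl)-6-(3-methylbut-2-en-1-yl)-4H-chromen-4-one
Conditions: HCl (1.25 M in MeOH), THF, 40 °C, short reaction time
Reagents that add atoms: none
Why: Acid-catalysed transacetalisation of the three aryl MOM ethers to methanol; dilute acid at mild temperature is the standard unmasking for prenylated polyphenols and is stopped before the prenyl group can cyclise onto a neighbouring phenol.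

## Compound list

1 | 2,4,6-trihydroxybenzaldehyde | O=Cc1c(O)cc(O)cc1O | starting material
2 | 2-hydroxy-4,6-bis(methoxymethoxy)benzaldehyde | COCOc1cc(O)c(C=O)c(OCOC)c1 | intermediate
3 | 1-bromo-3-methylbut-2-ene | CC(C)=CCBr | starting material
4 | 2,4-bis(methoxymethoxy)-6-[(3-methylbut-2-en-1-yl)oxy]benzaldehyde | CC(C)=CCOc1cc(OCOC)cc(OCOC)c1C=O | intermediate
5 | racemic 2,4-bis(methoxymethoxy)-5-(2-methylbut-3-en-2-yl)-6-oxocyclohexa-1,3-diene-1-carbaldehyde (ortho-dienone, not isolated) | C=CC(C)(C)C1C(OCOC)=CC(OCOC)=C(C=O)C1=O | intermediate
6 | 6-hydroxy-2,4-bis(methoxymethoxy)-3-(3-methylbut-2-en-1-yl)benzaldehyde (hydroxyl para to the prenyl group) | CC(C)=CCc1c(OCOC)cc(O)c(C=O)c1OCOC | intermediate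
7 | 2,4-dihydroxyacetophenone | CC(=O)c1ccc(O)cc1O | starting material
8 | 3-methylbut-2-enal | CC(C)=CC=O | starting material
9 | 4-acetyl-3-hydroxy-2-(3-methylbut-2-en-1-ylidene)cyclohexa-3,5-dien-1-one (oxatriene, geometry of the exocyclic alkene not defined, not isolated) | CC(=O)C1=C(O)C(=CC=C(C)C)C(=O)C=C1 | intermediate
10 | 1-(5-hydroxy-2,2-dimethyl-2H-chromen-6-yl)ethan-1-one | CC(=O)c1ccc2c(c1O)C=CC(C)(C)O2 | intermediate
11 | 1-[5-(methoxymethoxy)-2,2-dimethyl-2H-chromen-6-yl]ethan-1-one | CC(=O)c1ccc2c(c1OCOC)C=CC(C)(C)O2 | intermediate
12 | ({1-[5-(methoxymethoxy)-2,2-dimethyl-2H-chromen-6-yl]ethenyl}oxy)trimethylsilane (not isolated) | C=C(O[Si](C)(C)C)c1ccc2c(c1OCOC)C=CC(C)(C)O2 | intermediate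
13 | 2-bromo-1-[5-(methoxymethoxy)-2,2-dimethyl-2H-chromen-6-yl]ethan-1-one | O=C(CBr)c1ccc2c(c1OCOC)C=CC(C)(C)O2 | intermediate
14 | 6-{2-[5-(methoxymethoxy)-2,2-dimethyl-2H-chromen-6-yl]-2-oxoethoxy}-2,4-bis(methoxymethoxy)-3-(3-methylbut-2-en-1-yl)benzaldehyde | CC(C)=CCc1c(OCOC)cc(OCC(=O)c2ccc3c(c2OCOC)C=CC(C)(C)O3)c(C=O)c1OCOC | intermediate
15 | racemic 3-hydroxy-5,7-bis(methoxymethoxy)-3-[5-(methoxymethoxy)-2,2-dimethyl-2H-chromen-6-yl]-6-(3-methylbut-2-en-1-yl)chroman-4-one | CC(C)=CCc1c(OCOC)cc2OCC(O)(c3ccc4c(c3OCOC)C=CC(C)(C)O4)C(=O)c2c1OCOC | intermediate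
16 | racemic 5,7-bis(methoxymethoxy)-3-[5-(methoxymethoxy)-2,2-dimethyl-2H-chromen-6-yl]-6-(3-methylbut-2-en-1-yl)-4-oxochroman-3-yl chlorosulfite (mixture at sulfur, not isolated) | CC(C)=CCc1c(OCOC)cc2OCC(OS(=O)Cl)(c3ccc4c(c3OCOC)C=CC(C)(C)O4)C(=O)c2c1OCOC | intermediate
17 | 5,7-bis(methoxymethoxy)-3-[5-(methoxymethoxy)-2,2-dimethyl-2H-chromen-6-yl]-6-(3-methylbut-2-en-1-yl)-4H-chromen-4-one | CC(C)=CCc1c(OCOC)cc2occ(-c3ccc4c(c3OCOC)C=CC(C)(C)O4)c(=O)c2c1OCOC | intermediate
18 | angustone B, 5,7-dihydroxy-3-(5-hydroxy-2,2-dimethyl-2H-chromen-6-yl)-6-(3-methylbut-2-en-1-yl)-4H-chromen-4-one | CC(C)=CCc1c(O)cc2occ(-c3ccc4c(c3O)C=CC(C)(C)O4)c(=O)c2c1O | target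

## Step count and risks

Total step count: 10. Longest linear sequence: 7 steps (steps 1–3 or steps 4–6, then steps 7–10).

**Step 8 (key step).** The most likely failure is slow addition of the carbene to the electron-rich, doubly ortho-oxygenated aldehyde. Base-induced enolisation of the α-aryloxy ketone and aldol condensation onto the aldehyde would then take over, or the benzoin adduct would revert.

Fallback: this sets out from 14 and forms the same C3–C4 bond by reductive ketyl coupling. Samarium diiodide (SmI2, THF, −78 °C) reduces the aryl aldehyde to its ketyl, which adds to the tethered ketone in a six-membered closure. The product is 5,7-bis(methoxymethoxy)-3-[5-(methoxymethoxy)-2,2-dimethyl-2H-chromen-6-yl]-6-(3-methylbut-2-en-1-yl)chromane-3,4-diol F1, whose relative configuration does not matter. Oxidation of its secondary benzylic hydroxyl with SO3·pyridine, DMSO and Et3N, which does not cleave the diol, returns to the route at 15. The caveat is reductive loss of the α-aryloxy group, which the fast cyclisation of the aldehyde ketyl should precede.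

**Step 9.** The hindered tertiary hydroxyl sits next to a carbonyl group. Activation may be slow, ionisation at C3 is disfavoured by the ketone, and substitution by chloride may compete with elimination.

Fallback: this sets out from 15 and reverses the order of the last two operations. Treatment with HCl in MeOH removes the three MOM groups to give racemic 3,5,7-trihydroxy-3-(5-hydroxy-2,2-dimethyl-2H-chromen-6-yl)-6-(3-methylbut-2-en-1-yl)chroman-4-one F2. Its free 2'-hydroxyl expels the benzylic C3 hydroxyl on gentle warming through 3-(2,2-dimethyl-5-oxo-2H-chromen-6(5H)-ylidene)-5,7-dihydroxy-6-(3-methylbut-2-en-1-yl)chroman-4-one F3, an ortho-quinone methide. A proton shift from C2 then gives the chromone, so the sequence rejoins the route at 18.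

**Step 6.** Electrophilic bromine may add to the chromene double bond or brominate ring B, the ketone may be brominated twice, and traces of acid may cleave the MOM ether.

Fallback: this sets out from 11 and avoids halogen altogether. The potassium enolate (KN(SiMe3)2, THF, −78 °C) is hydroxylated with 2-(phenylsulfonyl)-3-phenyloxaziridine to 2-hydroxy-1-[5-(methoxymethoxy)-2,2-dimethyl-2H-chromen-6-yl]ethan-1-one F4. A Mitsunobu reaction of F4 with phenol 6 (PPh3, DIAD, THF) gives the ether under neutral conditions. The fallback comes back to the route at 14 and bypasses 13 and step 7.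

**Step 3.** Dienone 5 may enolise before the Cope shift, which would leave a reverse-prenyl group on the ortho carbon. The aldehyde and the MOM ethers may also suffer at 200 °C.

Fallback: this builds the same phenol by metalation chemistry. It sets out from 3 and purchased 1,3-bis(methoxymethoxy)benzene F5.

- Lithiation of F5 between the two MOM ethers (n-BuLi, THF, 0 °C, then CuI and 3) gives 1,3-bis(methoxymethoxy)-2-(3-methylbut-2-en-1-yl)benzene F6.
- Iridium-catalysed C–H borylation ([Ir(OMe)(cod)]2, 4,4'-di-tert-butyl-2,2'-bipyridine, B2pin2) at the only ring carbon without an ortho substituent gives 2-[3,5-bis(methoxymethoxy)-4-(3-methylbut-2-en-1-yl)phenyl]-4,4,5,5-tetramethyl-1,3,2-dioxaborolane F7.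
- Oxidation with H2O2 and NaOH gives 3,5-bis(methoxymethoxy)-4-(3-methylbut-2-en-1-yl)phenol F8.
- Magnesium-mediated ortho-formylation (MgCl2, Et3N, paraformaldehyde, MeCN, reflux) at either of the two equivalent ortho carbons rejoins the route at 6.

**Step 10.** Protonation of the prenyl alkene can lead to cyclisation onto the freed 5- or 7-hydroxyl, and methanol can add across the chromene double bond, before the last MOM group has left.

Fallback: this sets out from 17 and replaces Brønsted acid by silyl transfer. Me3SiOTf with 2,2'-bipyridyl (CH2Cl2, 0 °C to rt) converts the aryl MOM ethers into silyl ethers under weakly basic conditions. The product is 2,2-dimethyl-6-[6-(3-methylbut-2-en-1-yl)-4-oxo-5,7-bis(trimethylsilyloxy)-4H-chromen-3-yl]-5-(trimethylsilyloxy)-2H-chromene F9, which is hydrolysed by water or K2CO3 in MeOH at room temperature to return to the route at 18.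

## Further compounds

F1 | step 8 | 5,7-bis(methoxymethoxy)-3-[5-(methoxymethoxy)-2,2-dimethyl-2H-chromen-6-yl]-6-(3-methylbut-2-en-1-yl)chromane-3,4-diol (racemic, mixture of diastereomers) | CC(C)=CCc1c(OCOC)cc2OCC(O)(c3ccc4c(c3OCOC)C=CC(C)(C)O4)C(O)c2c1OCOC
F2 | step 9 | racemic 3,5,7-trihydroxy-3-(5-hydroxy-2,2-dimethyl-2H-chromen-6-yl)-6-(3-methylbut-2-en-1-yl)chroman-4-one | CC(C)=CCc1c(O)cc2OCC(O)(c3ccc4c(c3O)C=CC(C)(C)O4)C(=O)c2c1O
F3 | step 9 | 3-(2,2-dimethyl-5-oxo-2H-chromen-6(5H)-ylidene)-5,7-dihydroxy-6-(3-methylbut-2-en-1-yl)chroman-4-one (alkene geometry not defined) | CC(C)=CCc1c(O)cc2OCC(=C3C=CC4=C(C=CC(C)(C)O4)C3=O)C(=O)c2c1O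
F4 | step 6 | 2-hydroxy-1-[5-(methoxymethoxy)-2,2-dimethyl-2H-chromen-6-yl]ethan-1-one | OCC(=O)c1ccc2c(c1OCOC)C=CC(C)(C)O2
F5 | step 3 | 1,3-bis(methoxymethoxy)benzene | COCOc1cccc(OCOC)c1
F6 | step 3 | 1,3-bis(methoxymethoxy)-2-(3-methylbut-2-en-1-yl)benzene | CC(C)=CCc1c(OCOC)cccc1OCOC
F7 | step 3 | 2-[3,5-bis(methoxymethoxy)-4-(3-methylbut-2-en-1-yl)phenyl]-4,4,5,5-tetramethyl-1,3,2-dioxaborolane | CC(C)=CCc1c(OCOC)cc(cc1OCOC)B1OC(C)(C)C(C)(C)O1
F8 | step 3 | 3,5-bis(methoxymethoxy)-4-(3-methylbut-2-en-1-yl)phenol | CC(C)=CCc1c(OCOC)cc(O)cc1OCOC
F9 | step 10 | 2,2-dimethyl-6-[6-(3-methylbut-2-en-1-yl)-4-oxo-5,7-bis(trimethylsilyloxy)-4H-chromen-3-yl]-5-(trimethylsilyloxy)-2H-chromene | CC(C)=CCc1c(O[Si](C)(C)C)cc2occ(-c3ccc4c(c3O[Si](C)(C)C)C=CC(C)(C)O4)c(=O)c2c1O[Si](C)(C)C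
A1 | alternative 1 | 5-(methoxymethoxy)-2,2-dimethyl-2H-chromene | COCOc1cccc2c1C=CC(C)(C)O2
A2 | alternative 1 | 3-(methoxymethoxy)-2-(trimethylsilyl)phenyl trifluoromethanesulfonate | COCOc1cccc(OS(=O)(=O)C(F)(F)F)c1[Si](C)(C)C
A3 | alternative 2 | 3-{2-hydroxy-3-(3-methylbut-2-en-1-yl)-4-[(triisopropylsilyl)oxy]phenyl}-5,7-bis(methoxymethoxy)-6-(3-methylbut-2-en-1-yl)-4H-chromen-4-one | CC(C)=CCc1c(OCOC)cc2occ(-c3ccc(O[Si](C(C)C)(C(C)C)C(C)C)c(CC=C(C)C)c3O)c(=O)c2c1OCOC
A4 | alternative 2 | (E)-1-diazo-4-[5,7-bis(methoxymethoxy)-6-(3-methylbut-2-en-1-yl)-4-oxo-4H-chromen-3-yl]but-3-en-2-one | CC(C)=CCc1c(OCOC)cc2occ(/C=C/C(=O)C=[N+]=[N-])c(=O)c2c1OCOC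
A5 | alternative 2 | triisopropyl[(5-methylhex-4-en-1-yn-1-yl)oxy]silane | CC(C)=CCC#CO[Si](C(C)C)(C(C)C)C(C)C
A6 | alternative 3 | 5,7-dihydroxy-3-[5-(methoxymethoxy)-2,2-dimethyl-2H-chromen-6-yl]-6-(3-methylbut-2-en-1-yl)-4H-chromen-4-one | CC(C)=CCc1c(O)cc2occ(-c3ccc4c(c3OCOC)C=CC(C)(C)O4)c(=O)c2c1O
A7 | alternative 3 | 5-[5-(methoxymethoxy)-2,2-dimethyl-2H-chromen-6-yl]-2-methyl-3-(5-methylhex-4-enoyl)-4H-pyran-4-one | CC(C)=CCCC(=O)c1c(C)occ(-c2ccc3c(c2OCOC)C=CC(C)(C)O3)c1=O
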